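In the oxolane ring (O1, C2–C5) carbon C2 bears a methyl group and two carbon arms, the exocyclic bromovinyl group and ring carbon C3, that can both be drawn as vinyl groups; C2 is thus a latent divinyl(methyl)carbinol carbon that needs no configuration before the ring exists. The route disconnects C3–C4 as the alkene of a 2,5-dihydrofuran: one ring-closing metathesis with a chiral molybdenum alkylidene joins the vinyl group on C5 to one of two diastereotopic vinyl groups on C2, which closes the ring, sets C2 and keeps the other vinyl group for the bromovinyl arm. The precursor is the 3-methylpenta-1,4-dien-3-yl ether of (S)-1-(2-methyl-1,3-dioxolan-2-yl)prop-2-en-1-ol.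

Key step: step 10

Assumption (catalyst hand): the route is written for whichever antipode of the molybdenum catalyst is matched to (S)-configured 13.
Remark (locants): from 14 on, ring atoms carry the target's oxolane locants (O1; C2 quaternary; C3; C4; C5 bears the dioxolanyl group, later the side chain); "side-chain carbon" is the carbon attached to C5.
Assumption (supply): dimethyl diazomalonate 8 and anhydrous CrBr2 are purchased.

Step 1
Reactants: 1 ethyl (E)-4-oxopent-2-enoate; 2 ethane-1,2-diol
Product: 3 ethyl (E)-3-(2-methyl-1,3-dioxolan-2-yl)prop-2-enoate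
Conditions: PPTS (10 mol %), benzene, reflux, Dean–Stark trap
Reagents that add atoms: none
Why: Acid-catalysed ketalisation with azeotropic removal of water protects the ketone, which is far more reactive toward acetal formation than the ester, while the alkene stays conjugated to the ester and keeps its E geometry.

Step 2
Reactants: 3 ethyl (E)-3-(2-methyl-1,3-dioxolan-2-yl)prop-2-enoate
Product: 4 (E)-3-(2-methyl-1,3-dioxolan-2-yl)prop-2-en-1-ol
Conditions: i-Bu2AlH (2.2 equiv), CH2Cl2, −78 °C; Rochelle salt work-up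
Reagents that add atoms: none
Why: DIBAL-H reduces the α,β-unsaturated ester by 1,2-addition to the E allylic alcohol (ester reduction) and leaves the ketal untouched.

Step 3
Reactants: 4 (E)-3-(2-methyl-1,3-dioxolan-2-yl)prop-2-en-1-ol
Product: 5 [(2R,3S)-3-(2-methyl-1,3-dioxolan-2-yl)oxiran-2-yl]methanol
Conditions: Ti(OiPr)4 (10 mol %), D-(−)-diethyl tartrate (12 mol %), t-BuOOH (2 equiv), 4 Å molecular sieves, CH2Cl2, −20 °C
Reagents that add atoms: tert-butyl hydroperoxide, CC(C)(C)OO
Why: Katsuki–Sharpless asymmetric epoxidation of an E allylic alcohol, in which the D-(−)-tartrate ligand directs oxygen to the alkene face that makes the epoxide carbon next to the dioxolane (S) and the trans geometry of the alkene is carried into the epoxide.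

Step 4
Reactants: 5 [(2R,3S)-3-(2-methyl-1,3-dioxolan-2-yl)oxiran-2-yl]methanol
Product: 6 (2S,3S)-2-(iodomethyl)-3-(2-methyl-1,3-dioxolan-2-yl)oxirane
Conditions: I2, PPh3, imidazole, THF, 0 °C
Reagents that add atoms: iodine, II
Why: Appel-type iodination (PPh3/I2/imidazole) converts the primary alcohol into the iodide by SN2 displacement of the oxyphosphonium group without touching the epoxide stereocentres.

Step 5
Reactants: 6 (2S,3S)-2-(iodomethyl)-3-(2-methyl-1,3-dioxolan-2-yl)oxirane
Product: 7 (1S)-1-(2-methyl-1,3-dioxolan-2-yl)prop-2-en-1-ol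
Conditions: Zn dust, EtOH, 78 °C
Reagents that add atoms: none
Why: Zinc inserts into the C–I bond and the organozinc eliminates across the epoxide (reductive opening of a 2,3-epoxy iodide), which shifts the alkene to the terminus and frees the secondary allylic alcohol without breaking the C–O bond at the stereocentre, so the (S) configuration set in step 3 is kept.

Step 6
Reactants: 7 (1S)-1-(2-methyl-1,3-dioxolan-2-yl)prop-2-en-1-ol; 8 dimethyl diazomalonate
Product: 9 dimethyl 2-{[(1S)-1-(2-methyl-1,3-dioxolan-2-yl)prop-2-en-1-yl]oxy}propanedioate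
Conditions: Rh2(OAc)4 (1 mol %), CH2Cl2, 40 °C, slow addition of 8
Reagents that add atoms: none
Why: Rhodium-carbenoid O–H insertion of the diazomalonate makes the crowded ether C–O bond without any substitution at the carbinol carbon, so its configuration is retained, and insertion into the O–H bond is much faster than cyclopropanation of the vinyl group.

Step 7
Reactants: 9 dimethyl 2-{[(1S)-1-(2-methyl-1,3-dioxolan-2-yl)prop-2-en-1-yl]oxy}propanedioate
Product: 10 dimethyl 2-methyl-2-{[(1S)-1-(2-methyl-1,3-dioxolan-2-yl)prop-2-en-1-yl]oxy}propanedioate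
Conditions: NaH, MeI, THF, 0 → 25 °C
Reagents that add atoms: iodomethane, CI
Why: Malonic ester alkylation: the sodium enolate of the alkoxymalonate is C-methylated by iodomethane to the fully substituted ether carbon, which carries two identical ester arms and is therefore not a stereocentre.

Step 8
Reactants: 10 dimethyl 2-methyl-2-{[(1S)-1-(2-methyl-1,3-dioxolan-2-yl)prop-2-en-1-yl]oxy}propanedioate
Product: 11 2-methyl-2-{[(1S)-1-(2-methyl-1,3-dioxolan-2-yl)prop-2-en-1-yl]oxy}propane-1,3-diol
Conditions: LiAlH4, THF, 0 °C; aqueous NaOH work-up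
Reagents that add atoms: none
Why: LiAlH4 reduces both ester groups to primary alcohols (ester reduction) while ketal and terminal alkene are inert.

Step 9
Reactants: 11 2-methyl-2-{[(1S)-1-(2-methyl-1,3-dioxolan-2-yl)prop-2-en-1-yl]oxy}propane-1,3-diol
Product: 13 2-methyl-2-{(1S)-1-[(3-methylpenta-1,4-dien-3-yl)oxy]prop-2-en-1-yl}-1,3-dioxolane, via dialdehyde 12 (not isolated)
Conditions: Dess–Martin periodinane (2.5 equiv), CH2Cl2, 25 °C; quick extractive work-up, crude 12 used at once; Ph3P=CH2 (from Ph3PCH3Br, KN(SiMe3)2), THF, −78 → 25 °C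
Reagents that add atoms: methyltriphenylphosphonium bromide, C[P+](c1ccccc1)(c1ccccc1)c1ccccc1.[Br-]
Why: Dess–Martin oxidation gives the non-enolisable dialdehyde, which is used at once because 2,2-disubstituted malonaldehydes hydrate and deformylate on storage, and double Wittig methylenation turns both formyl groups into the two equivalent vinyl groups.

Step 10
Reactants: 13 2-methyl-2-{(1S)-1-[(3-methylpenta-1,4-dien-3-yl)oxy]prop-2-en-1-yl}-1,3-dioxolane
Product: 14 (2S,5S)-2-ethenyl-2-methyl-5-(2-methyl-1,3-dioxolan-2-yl)-2,5-dihydrofuran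
Conditions: Mo(N-2,6-iPr2C6H3)(CHCMe2Ph)[3,3′-tBu2-5,5′,6,6′-Me4-1,1′-biphenyl-2,2′-diolate] (5 mol %, matched antipode), benzene (0.05 M), 22 °C, N2 sweep to remove ethene
Reagents that add atoms: none
Why: Ring-closing alkene metathesis: the molybdenum alkylidene exchanges onto a terminal alkene, preferentially the vinyl group on the secondary carbinol carbon, then adds across one of the two vinyl groups on the quaternary carbon to a molybdacyclobutane whose cycloreversion forms the C3=C4 bond and releases ethene. The closest known reaction type is the molybdenum-catalysed desymmetrising ring-closing metathesis of divinyl carbinol allyl ethers to 2,5-dihydrofurans, which tolerates fully substituted ether carbons. The one ring formed is the five-membered oxacycle, closed by joining two alkene termini across the ether oxygen; this is the only productive mode, since the two geminal vinyl groups cannot close onto each other. The new stereocentre C2 is fixed by which diastereotopic vinyl group enters the metallacycle, the two transition states being diastereomeric through the existing C5 centre and through the chiral biphenolate on molybdenum. The step needs the surviving vinyl group cis to the dioxolanyl group, which is secured by using the catalyst antipode whose preference reinforces the substrate bias and by sweeping out ethene so that closure is not reversed.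

Step 11
Reactants: 14 (2S,5S)-2-ethenyl-2-methyl-5-(2-methyl-1,3-dioxolan-2-yl)-2,5-dihydrofuran
Product: 15 (1R,2S,4S,5S)-2-ethenyl-2-methyl-4-(2-methyl-1,3-dioxolan-2-yl)-3,6-dioxabicyclo[3.1.0]hexane
Conditions: dimethyldioxirane (1.2 equiv, in acetone), CH2Cl2, 0 °C
Reagents that add atoms: dimethyldioxirane, CC1(C)OO1
Why: Epoxidation by dimethyldioxirane is chemoselective for the cis-disubstituted ring alkene over the monosubstituted vinyl group on a quaternary carbon (electrophilic oxidant) and facially selective for the side that holds only the C2 methyl group, anti to the vinyl group and to the dioxolanyl group, which fixes the configuration of both epoxide carbons.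

Step 12
Reactants: 15 (1R,2S,4S,5S)-2-ethenyl-2-methyl-4-(2-methyl-1,3-dioxolan-2-yl)-3,6-dioxabicyclo[3.1.0]hexane
Product: 16 (2S,3R,4S,5S)-4-chloro-5-ethenyl-5-methyl-2-(2-methyl-1,3-dioxolan-2-yl)oxolan-3-ol
Conditions: LiCl (6 equiv), AcOH (3 equiv), THF, 50 °C
Reagents that add atoms: lithium chloride, [Li+].[Cl-]
Why: Halohydrin formation by SN2 opening of the epoxide with chloride under mild acid activation: backside attack at C3 inverts that carbon and places chlorine cis to the vinyl group and the C5 substituent, and C3 rather than C4 is attacked because the approach to C4 on that face runs past the quaternary dioxolane carbon on C5 whereas the approach to C3 runs past the flat vinyl group only.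

Step 13
Reactants: 16 (2S,3R,4S,5S)-4-chloro-5-ethenyl-5-methyl-2-(2-methyl-1,3-dioxolan-2-yl)oxolan-3-ol
Product: 17 O-[(2S,3R,4S,5S)-4-chloro-5-ethenyl-5-methyl-2-(2-methyl-1,3-dioxolan-2-yl)oxolan-3-yl] O-phenyl carbonothioate
Conditions: PhOC(S)Cl, pyridine, DMAP (cat.), CH2Cl2, 0 → 25 °C
Reagents that add atoms: O-phenyl chlorothionoformate, S=C(Cl)Oc1ccccc1
Why: Acylation of the secondary C4 alcohol with phenyl chlorothionoformate gives the thionocarbonate needed for radical deoxygenation (first stage of the Barton–McCombie sequence).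

Step 14
Reactants: 17 O-[(2S,3R,4S,5S)-4-chloro-5-ethenyl-5-methyl-2-(2-methyl-1,3-dioxolan-2-yl)oxolan-3-yl] O-phenyl carbonothioate
Product: 18 (2S,3S,5S)-3-chloro-2-ethenyl-2-methyl-5-(2-methyl-1,3-dioxolan-2-yl)oxolane
Conditions: Bu3SnH (1.5 equiv), AIBN (cat.), toluene, 90 °C
Reagents that add atoms: none
Why: Barton–McCombie deoxygenation: the tributyltin radical adds to the thiocarbonyl group, the C4–O bond fragments, and the secondary C4 radical is reduced by Bu3SnH faster than it can expel the β-chlorine atom, so the C3 chloride and its configuration survive.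

Step 15
Reactants: 18 (2S,3S,5S)-3-chloro-2-ethenyl-2-methyl-5-(2-methyl-1,3-dioxolan-2-yl)oxolane
Product: 20 (2S,3S,5S)-3-chloro-2-methyl-5-(2-methyl-1,3-dioxolan-2-yl)oxolane-2-carbaldehyde, via ozonide 19 (not isolated)
Conditions: O3, CH2Cl2, −78 °C; then Me2S, −78 → 25 °C
Reagents that add atoms: ozone, [O-][O+]=O
Why: Ozonolysis with reductive work-up cleaves the only alkene left to the aldehyde, which has no α-hydrogen and therefore cannot epimerise at C2.

Step 16
Reactants: 20 (2S,3S,5S)-3-chloro-2-methyl-5-(2-methyl-1,3-dioxolan-2-yl)oxolane-2-carbaldehyde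
Product: 21 (2S,3S,5S)-2-[(E)-2-bromoethenyl]-3-chloro-2-methyl-5-(2-methyl-1,3-dioxolan-2-yl)oxolane
Conditions: CrBr2 (6 equiv), CHBr3 (2 equiv), THF, 0 → 25 °C
Reagents that add atoms: bromoform, BrC(Br)Br
Why: Takai olefination: the geminal dichromium reagent formed from bromoform and divalent chromium adds to the aldehyde and eliminates to the E bromoalkene, and CrBr2 is chosen over CrCl2 so that no chloride is exchanged into the alkenyl halide.

Step 17
Reactants: 21 (2S,3S,5S)-2-[(E)-2-bromoethenyl]-3-chloro-2-methyl-5-(2-methyl-1,3-dioxolan-2-yl)oxolane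
Product: 22 1-[(2S,4S,5S)-5-[(E)-2-bromoethenyl]-4-chloro-5-methyloxolan-2-yl]ethan-1-one
Conditions: 2 M HCl, THF, 25 °C
Reagents that add atoms: water, O
Why: Acid-catalysed hydrolysis of the dioxolane frees the methyl ketone (ketal deprotection) under conditions that leave the alkyl chloride, the bromoalkene and the oxolane ring untouched and are too mild to enolise the ketone toward C5.

Step 18
Reactants: 22 1-[(2S,4S,5S)-5-[(E)-2-bromoethenyl]-4-chloro-5-methyloxolan-2-yl]ethan-1-one
Product: 24 1-[(2S,4S,5S)-5-[(E)-2-bromoethenyl]-4-chloro-5-methyloxolan-2-yl]-2-chloroethan-1-one, via silyl enol ether 23 (not isolated)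
Conditions: LiN(iPr)2, Me3SiCl, THF, −78 °C; then N-chlorosuccinimide, THF, 0 °C
Reagents that add atoms: N-chlorosuccinimide, ClN1C(=O)CCC1=O
Why: Kinetic deprotonation by LiN(iPr)2 takes place at the methyl group, not at the hindered α-alkoxy C5–H, and in situ silylation gives the terminal silyl enol ether, whose chlorination by N-chlorosuccinimide gives the chloromethyl ketone (α-halogenation via a silyl enol ether) without loss of configuration at C5.

Step 19
Reactants: 24 1-[(2S,4S,5S)-5-[(E)-2-bromoethenyl]-4-chloro-5-methyloxolan-2-yl]-2-chloroethan-1-one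
Product: 25 (2S)-2-[(2S,4S,5S)-5-[(E)-2-bromoethenyl]-4-chloro-5-methyloxolan-2-yl]-1-chloropropan-2-ol
Conditions: MeMgBr (1.5 equiv), CH2Cl2/Et2O, −78 °C; aqueous NH4Cl at −78 °C
Reagents that add atoms: methylmagnesium bromide, C[Mg]Br
Why: Chelation-controlled Grignard addition (Cram chelate model): magnesium bridges the ketone oxygen and the ring oxygen, and the methyl group adds to the face of the five-membered chelate that carries only the C5 hydrogen, which sets the carbinol carbon as (S).

Step 20
Reactants: 25 (2S)-2-[(2S,4S,5S)-5-[(E)-2-bromoethenyl]-4-chloro-5-methyloxolan-2-yl]-1-chloropropan-2-ol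
Product: 26 (2S,3S,5S)-5-[(2S)-2-bromo-1-chloropropan-2-yl]-2-[(E)-2-bromoethenyl]-3-chloro-2-methyloxolane
Conditions: Me3SiBr (3 equiv), CH2Cl2, −20 → 20 °C, dark
Reagents that add atoms: bromotrimethylsilane, C[Si](C)(C)Br
Why: Conversion of a tertiary alcohol into the tertiary bromide with Me3SiBr (ionising substitution of the silylated alcohol): because an open cation here is disfavoured by the flanking C–Cl and ring C–O bonds, ionisation is expected to go with backside participation of the chlorine atom to a bridged chloronium ion that bromide opens at the tertiary carbon, and the two inversions leave bromine in the place of oxygen (retention through neighbouring-group participation).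

Compound list
1 | ethyl (E)-4-oxopent-2-enoate | CCOC(=O)/C=C/C(C)=O | starting material
2 | ethane-1,2-diol (ethylene glycol) | OCCO | starting material
3 | ethyl (E)-3-(2-methyl-1,3-dioxolan-2-yl)prop-2-enoate | CCOC(=O)/C=C/C1(C)OCCO1 | intermediate
4 | (E)-3-(2-methyl-1,3-dioxolan-2-yl)prop-2-en-1-ol | OC/C=C/C1(C)OCCO1 | intermediate
5 | [(2R,3S)-3-(2-methyl-1,3-dioxolan-2-yl)oxiran-2-yl]methanol (trans epoxide) | OC[C@H]1O[C@@H]1C2(C)OCCO2 | intermediate
6 | (2S,3S)-2-(iodomethyl)-3-(2-methyl-1,3-dioxolan-2-yl)oxirane (same spatial arrangement as 5) | IC[C@H]1O[C@@H]1C2(C)OCCO2 | intermediate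
7 | (1S)-1-(2-methyl-1,3-dioxolan-2-yl)prop-2-en-1-ol | CC1(OCCO1)[C@@H](O)C=C | intermediate
8 | dimethyl 2-diazopropanedioate (dimethyl diazomalonate) | COC(=O)C(=[N+]=[N-])C(=O)OC | starting material
9 | dimethyl 2-{[(1S)-1-(2-methyl-1,3-dioxolan-2-yl)prop-2-en-1-yl]oxy}propanedioate | CC1(OCCO1)[C@@H](OC(C(=O)OC)C(=O)OC)C=C | intermediate
10 | dimethyl 2-methyl-2-{[(1S)-1-(2-methyl-1,3-dioxolan-2-yl)prop-2-en-1-yl]oxy}propanedioate | CC1(OCCO1)[C@@H](OC(C)(C(=O)OC)C(=O)OC)C=C | intermediate
11 | 2-methyl-2-{[(1S)-1-(2-methyl-1,3-dioxolan-2-yl)prop-2-en-1-yl]oxy}propane-1,3-diol | CC1(OCCO1)[C@@H](OC(C)(CO)CO)C=C | intermediate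
12 | 2-methyl-2-{[(1S)-1-(2-methyl-1,3-dioxolan-2-yl)prop-2-en-1-yl]oxy}propanedial | CC1(OCCO1)[C@@H](OC(C)(C=O)C=O)C=C | intermediate
13 | 2-methyl-2-{(1S)-1-[(3-methylpenta-1,4-dien-3-yl)oxy]prop-2-en-1-yl}-1,3-dioxolane (metathesis precursor) | CC1(OCCO1)[C@@H](OC(C)(C=C)C=C)C=C | intermediate
14 | (2S,5S)-2-ethenyl-2-methyl-5-(2-methyl-1,3-dioxolan-2-yl)-2,5-dihydrofuran (vinyl cis to the dioxolanyl group) | CC1(OCCO1)[C@@H]2C=C[C@](C)(C=C)O2 | intermediate
15 | (1R,2S,4S,5S)-2-ethenyl-2-methyl-4-(2-methyl-1,3-dioxolan-2-yl)-3,6-dioxabicyclo[3.1.0]hexane (epoxide oxygen cis to the methyl group) | CC1(OCCO1)[C@@H]2[C@H]3O[C@H]3[C@](C)(C=C)O2 | intermediate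
16 | (2S,3R,4S,5S)-4-chloro-5-ethenyl-5-methyl-2-(2-methyl-1,3-dioxolan-2-yl)oxolan-3-ol (target locants: 3-chloro cis to vinyl, 4-hydroxy trans to chlorine) | CC1(OCCO1)[C@@H]2[C@@H](O)[C@H](Cl)[C@](C)(C=C)O2 | intermediate
17 | O-[(2S,3R,4S,5S)-4-chloro-5-ethenyl-5-methyl-2-(2-methyl-1,3-dioxolan-2-yl)oxolan-3-yl] O-phenyl carbonothioate | CC1(OCCO1)[C@@H]2[C@@H](OC(=S)Oc3ccccc3)[C@H](Cl)[C@](C)(C=C)O2 | intermediate
18 | (2S,3S,5S)-3-chloro-2-ethenyl-2-methyl-5-(2-methyl-1,3-dioxolan-2-yl)oxolane | CC1(OCCO1)[C@@H]2C[C@H](Cl)[C@](C)(C=C)O2 | intermediate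
19 | 3-[(2S,3S,5S)-3-chloro-2-methyl-5-(2-methyl-1,3-dioxolan-2-yl)oxolan-2-yl]-1,2,4-trioxolane (ozonide, both epimers at the trioxolane carbon) | CC1(OCCO1)[C@@H]2C[C@H](Cl)[C@](C)(C3OCOO3)O2 | intermediate
20 | (2S,3S,5S)-3-chloro-2-methyl-5-(2-methyl-1,3-dioxolan-2-yl)oxolane-2-carbaldehyde | CC1(OCCO1)[C@@H]2C[C@H](Cl)[C@](C)(C=O)O2 | intermediate
21 | (2S,3S,5S)-2-[(E)-2-bromoethenyl]-3-chloro-2-methyl-5-(2-methyl-1,3-dioxolan-2-yl)oxolane | CC1(OCCO1)[C@@H]2C[C@H](Cl)[C@](C)(/C=C/Br)O2 | intermediate
22 | 1-[(2S,4S,5S)-5-[(E)-2-bromoethenyl]-4-chloro-5-methyloxolan-2-yl]ethan-1-one | CC(=O)[C@@H]1C[C@H](Cl)[C@](C)(/C=C/Br)O1 | intermediate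
23 | [(1-{(2S,4S,5S)-5-[(E)-2-bromoethenyl]-4-chloro-5-methyloxolan-2-yl}ethenyl)oxy]trimethylsilane | C=C(O[Si](C)(C)C)[C@@H]1C[C@H](Cl)[C@](C)(/C=C/Br)O1 | intermediate
24 | 1-[(2S,4S,5S)-5-[(E)-2-bromoethenyl]-4-chloro-5-methyloxolan-2-yl]-2-chloroethan-1-one | ClCC(=O)[C@@H]1C[C@H](Cl)[C@](C)(/C=C/Br)O1 | intermediate
25 | (2S)-2-[(2S,4S,5S)-5-[(E)-2-bromoethenyl]-4-chloro-5-methyloxolan-2-yl]-1-chloropropan-2-ol | C[C@@](O)(CCl)[C@@H]1C[C@H](Cl)[C@](C)(/C=C/Br)O1 | intermediate
26 | (2S,3S,5S)-5-[(2S)-2-bromo-1-chloropropan-2-yl]-2-[(E)-2-bromoethenyl]-3-chloro-2-methyloxolane | C[C@@](Br)(CCl)[C@@H]1C[C@H](Cl)[C@](C)(/C=C/Br)O1 | target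

Total step count: 20.
Longest linear sequence: 20 steps (1 to 26); 2 and 8 are purchased inputs.

Steps most likely to fail

Step 20. What may go wrong: ionisation without help from the neighbouring chlorine, which would pass through an open cation and lose the configuration at the side-chain carbon; elimination toward alkenes; or participation of the ring oxygen with ring enlargement. Fallback (sets out from 22, returns at 26): Wittig methylenation of 22 (Ph3P=CH2, THF, 0 °C) gives the isopropenyl compound (2S,3S,5S)-2-[(E)-2-bromoethenyl]-3-chloro-2-methyl-5-(prop-1-en-2-yl)oxolane F1. Ene-type allylic chlorination with hypochlorous acid (Ca(OCl)2, CO2, CH2Cl2/H2O, 0 °C) gives the 2-(chloromethyl)allyl compound (2S,3S,5S)-2-[(E)-2-bromoethenyl]-3-chloro-5-(3-chloroprop-1-en-2-yl)-2-methyloxolane F2. Ionic Markovnikov addition of dry HBr (CH2Cl2, −40 °C, dark) then gives 26 together with its side-chain epimer (2S,3S,5S)-5-[(2R)-2-bromo-1-chloropropan-2-yl]-2-[(E)-2-bromoethenyl]-3-chloro-2-methyloxolane F3, which is removed by preparative HPLC. Here the placement of bromine and chlorine follows from regiochemistry alone, and separation takes the place of stereocontrol at that one carbon.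

Step 12. What may go wrong: chloride entering at C4 instead of C3, or an opening so slow that the acid reaches the ketal first. Fallback (sets out from 15, returns at 18): the same steric bias is used in reverse with hydride. LiBHEt3 (THF, 0 → 25 °C) reduces 15 at whichever epoxide carbon is open to nucleophiles; if that is C4, the product is the C3 alcohol (2S,3R,5S)-2-ethenyl-2-methyl-5-(2-methyl-1,3-dioxolan-2-yl)oxolan-3-ol F4, with hydroxyl trans to the vinyl group. Its chloromethanesulfonate (2S,3R,5S)-2-ethenyl-2-methyl-5-(2-methyl-1,3-dioxolan-2-yl)oxolan-3-yl chloromethanesulfonate F5 (ClCH2SO2Cl, pyridine, 0 °C) is displaced by LiCl (DMF, 60 °C, SN2 with inversion) to give 18, and steps 13 and 14 fall away.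

Step 10. What may go wrong: weak discrimination between the two diastereotopic vinyl groups, or erosion of the ratio by reversible metathesis. Fallback (sets out from 7, returns at 14): C2 is fixed before the ring is closed. Palladium-catalysed branched-selective addition of 7 to 2-methyl-2-vinyloxirane (Pd2(dba)3·CHCl3, chiral N,N′-(trans-cyclohexane-1,2-diyl)bis[2-(diphenylphosphino)benzamide], BEt3 cat., CH2Cl2, 25 °C) gives the tertiary ether (2R)-2-methyl-2-{[(1S)-1-(2-methyl-1,3-dioxolan-2-yl)prop-2-en-1-yl]oxy}but-3-en-1-ol F6, whose ether carbon is set by the ligand. Ring-closing metathesis with the second-generation ruthenium benzylidene catalyst RuCl2(=CH-2-iPrOC6H4)(H2IMes) (CH2Cl2, 40 °C) can engage only its single vinyl group and gives [(2R,5S)-2-methyl-5-(2-methyl-1,3-dioxolan-2-yl)-2,5-dihydrofuran-2-yl]methanol F7. Dess–Martin oxidation to (2R,5S)-2-methyl-5-(2-methyl-1,3-dioxolan-2-yl)-2,5-dihydrofuran-2-carbaldehyde F8 and Wittig methylenation (Ph3P=CH2, THF) give 14.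

Further compounds
F1 | step 20 | (2S,3S,5S)-2-[(E)-2-bromoethenyl]-3-chloro-2-methyl-5-(prop-1-en-2-yl)oxolane | C=C(C)[C@@H]1C[C@H](Cl)[C@](C)(/C=C/Br)O1
F2 | step 20 | (2S,3S,5S)-2-[(E)-2-bromoethenyl]-3-chloro-5-(3-chloroprop-1-en-2-yl)-2-methyloxolane | C=C(CCl)[C@@H]1C[C@H](Cl)[C@](C)(/C=C/Br)O1
F3 | step 20 | (2S,3S,5S)-5-[(2R)-2-bromo-1-chloropropan-2-yl]-2-[(E)-2-bromoethenyl]-3-chloro-2-methyloxolane | C[C@](Br)(CCl)[C@@H]1C[C@H](Cl)[C@](C)(/C=C/Br)O1
F4 | step 12 | (2S,3R,5S)-2-ethenyl-2-methyl-5-(2-methyl-1,3-dioxolan-2-yl)oxolan-3-ol | CC1(OCCO1)[C@@H]2C[C@@H](O)[C@](C)(C=C)O2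
F5 | step 12 | (2S,3R,5S)-2-ethenyl-2-methyl-5-(2-methyl-1,3-dioxolan-2-yl)oxolan-3-yl chloromethanesulfonate | CC1(OCCO1)[C@@H]2C[C@@H](OS(=O)(=O)CCl)[C@](C)(C=C)O2
F6 | step 10 | (2R)-2-methyl-2-{[(1S)-1-(2-methyl-1,3-dioxolan-2-yl)prop-2-en-1-yl]oxy}but-3-en-1-ol | CC1(OCCO1)[C@@H](O[C@@](C)(CO)C=C)C=C
F7 | step 10 | [(2R,5S)-2-methyl-5-(2-methyl-1,3-dioxolan-2-yl)-2,5-dihydrofuran-2-yl]methanol | CC1(OCCO1)[C@@H]2C=C[C@](C)(CO)O2
F8 | step 10 | (2R,5S)-2-methyl-5-(2-methyl-1,3-dioxolan-2-yl)-2,5-dihydrofuran-2-carbaldehyde | CC1(OCCO1)[C@@H]2C=C[C@](C)(C=O)O2
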